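## Analysis of the target

Compound 12 is a depside: two benzene rings joined by an aryl ester, with no stereocentre and no ring to build beyond the two arenes. Ring A is a 2',4'-dimethoxy-6'-propylbenzoyl unit whose carbonyl carbon is flanked by the C2' methoxy and the C6' propyl group. Ring B is a salicylic acid (C1 carboxyl, C2 hydroxyl, C6 pentyl) that carries the ester oxygen at C4. The sensitive groups are the aryl ester, which has a phenoxide leaving group and is open to alcoholysis and acyl transfer, and the C1 carboxyl, which lies ortho and para to oxygen and is lost as carbon dioxide on heating in acid. The difficulty is twofold: an ester has to be made from a di-ortho-substituted benzoic acid, and the three acidic oxygens of ring B have to be told apart so that only O4 is acylated. The strategy rests on one feature of ring B: without the C1 carboxyl it is a 5-pentylresorcinol ring with a mirror plane through C3 and C6, so the C2 and C4 hydroxyls are equivalent and a monoester is a single compound. In that monoester C1 is ortho to the free C2 hydroxyl and para to the C4 acyloxy oxygen, so a metal held on the phenoxide can deliver carbon dioxide there as the last step.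

## Retrosynthetic reasoning

**C1–carboxyl bond of ring B.** Target 12 is cut between C1 and the carboxyl carbon, which leads back to the monodepside 8 and carbon dioxide 9. This is the only cut that restores the symmetry of ring B, and it removes the need to protect the C2 hydroxyl and the acid. It also places the most fragile group of 12 at the very end. The forward reaction has to carboxylate ortho to the phenol, at C1 and not at C3, without breaking the ester. It is planned as a magnesium-templated carboxylation that runs through the phenoxide 10 and the chelate 11.

**Ester bond between the ring A carbonyl and O4.** Depside 8 is cut at the acyl C–O bond into olivetol 6 and the acid chloride 7, which comes from acid 5. Diol 6 is purchasable and its two hydroxyls are equivalent, so the only selectivity issue is mono- against bis-acylation, and an excess of 6 handles that. The forward step must force a hindered acyl chloride onto a phenol, which calls for nucleophilic catalysis.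

**C1'–carboxyl bond of ring A.** Acid 5 is taken back through aldehyde 4 to the arene 2. The carbon is introduced by electrophilic formylation (through iminium 3) and then raised to the acid oxidation level. Electrophilic substitution is chosen over directed metalation of 2, because metalation would occur between the two methoxy groups, whereas an electrophile enters para to one methoxy group, beside the propyl chain, as 5 requires.

**The two O–methyl bonds.** Arene 2 is cut at both methyl ethers, back to the resorcinol 1, which already carries the propyl chain in the right place.

## Alternatives that were turned down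

**Alternative 1:** Ring A is disconnected at C1'–C2' and C5'–C6'. The depside ester is then made early, as the unhindered alkynoate A2 of the protected ring B phenol A4. In the key step A2 would undergo a [4+2] cycloaddition with the silyl ketene acetal diene A3, and loss of silanol would aromatise the adduct to the dibenzyl-protected depside A1. Double hydrogenolysis of A1 would give 12.
- For: the ester is formed before its carbonyl is crowded, and the polarity of A3 fixes the ring A substitution pattern. The ring B carboxyl is present from the start, so no site question arises at C1. On that point this route is stronger than the chosen one.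
- Against: a β-alkyl alkynoate is a sluggish dienophile. At the temperatures needed, the electron-rich A3 can instead acylate itself on the aryl ester carbonyl of A2, which is an active ester. A4 has to be made with its oxygens differentiated, A3 is moisture-sensitive, and the route runs to about twice the length.
- In its place the chosen route offers a purchased symmetric diol, no protecting groups and five steps.

**Alternative 2:** The depside C–O bond and the C1'–C6' bond of ring A are both disconnected. Thermolysis of the diketo-dioxinone A6 would release an acylketene, which the C4 phenol of A4 traps to give the aryl triketoester A7. Aldol closure of C2 onto the C7 ketone, followed by dehydration, would give the resorcylate A5.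
- For: ketene capture is insensitive to steric hindrance, one operation makes both the ester and ring A, and the ring B carboxyl is again already in place. On ester formation this route is at least as strong as the chosen one.
- Against: A5 has two free ring A hydroxyls that must both be methylated to reach A1. The C2' hydroxyl is hydrogen-bonded to the ester carbonyl, and base acting on an aryl salicylate invites cleavage through the neighbouring phenoxide. A7 can also close to a pyrone with expulsion of A4, since the aryloxide is a good leaving group. A6 and A4 each need several steps.
- The chosen route installs the methyl ethers before the ester exists and is much shorter.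

**Alternative 3:** The bond between the ester oxygen and C4 of ring B is disconnected. The ring A acid A10 (the same compound as 5) would be O-arylated by the ring B boronic acid A9 in a copper-mediated oxidative coupling under air with a divalent copper salt. This would give the protected depside A8, and acid would then remove both protecting groups to give 12.
- For: the new bond is made at the carboxylate oxygen, away from the hindered carbonyl, so the ortho substituents of ring A do not matter. There is no site ambiguity on ring B, and one acid step deprotects everything. On both points it is stronger than the chosen route.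
- Against: A9 is a doubly protected, C4-borylated olivetolic acid that takes many steps to make. Carboxylates are weaker partners than phenols or amines in this coupling, so protodeboronation and oxidation of the boronic acid compete. The final acid treatment exposes a decarboxylation-prone salicylic acid to the conditions that endanger it.
- The chosen route accepts a hindered acylation and a site question in exchange for far fewer steps and no protecting groups.

Key step: step 5

Remark: ring B is numbered as in the target throughout (C1 carboxyl, C2 hydroxyl, C4 acyloxy, C6 pentyl), and ring A carries primed numbers. Diol 1 and the 2 M DMF solution of MeOMgOCO2Me are taken to be purchasable; the reagent is otherwise made by passing carbon dioxide 9 into Mg(OMe)2 in DMF.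

## Route

Step 1
Reactants: 1 5-propylbenzene-1,3-diol (divarinol)
Product: 2 1,3-dimethoxy-5-propylbenzene
Conditions: MeI (2.5 equiv), K2CO3 (3 equiv), DMF, rt
Reagents that add atoms: iodomethane, CI
Why: Williamson ether synthesis; both phenoxides of 1 are alkylated by SN2 on iodomethane, no other nucleophilic site competes and no stereocentre is involved.

Step 2
Reactants: 2 1,3-dimethoxy-5-propylbenzene
Product: 4 2,4-dimethoxy-6-propylbenzaldehyde, via aryl dimethyliminium chloride 3 (not isolated)
Conditions: POCl3 (1.5 equiv), DMF, 0 °C to 70 °C; then aq NaOAc, rt
Reagents that add atoms: N,N-dimethylformamide, CN(C)C=O; water, O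
Why: Vilsmeier–Haack formylation; the chloroiminium electrophile enters para to one methoxy group and ortho to the other, next to the propyl chain, as is usual for 5-alkylresorcinol dimethyl ethers, with only minor attack between the two methoxy groups. Aqueous acetate hydrolyses iminium 3 to the aldehyde.

Step 3
Reactants: 4 2,4-dimethoxy-6-propylbenzaldehyde
Product: 5 2,4-dimethoxy-6-propylbenzoic acid
Conditions: NaClO2, NaH2PO4, 2-methyl-2-butene, t-BuOH/H2O, 0 °C to rt
Reagents that add atoms: sodium chlorite, [Na+].[O-]Cl=O
Why: Pinnick (Lindgren) oxidation; chlorous acid adds to the aldehyde and fragments to the acid and HOCl, which 2-methyl-2-butene traps before it can chlorinate the electron-rich ring. The methyl ethers are untouched.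

Step 4
Reactants: 5 2,4-dimethoxy-6-propylbenzoic acid; 6 olivetol (5-pentylbenzene-1,3-diol, 3 equiv)
Product: 8 3-hydroxy-5-pentylphenyl 2,4-dimethoxy-6-propylbenzoate, via 2,4-dimethoxy-6-propylbenzoyl chloride 7 (not isolated)
Conditions: (COCl)2, cat. DMF, CH2Cl2, 0 °C to rt, evaporate; then slow addition to 6 (3 equiv), Et3N, DMAP (0.1 equiv), CH2Cl2, 0 °C to rt
Reagents that add atoms: none
Why: Acid chloride formation with chloroiminium catalysis, then DMAP-catalysed O-acylation of the phenol through the acylpyridinium ion. The two hydroxyls of 6 are equivalent, so the monoester is a single compound, and the threefold excess of 6 with slow addition of 7 should keep the bis-ester low (surplus 6 is recovered).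

Step 5
Reactants: 8 3-hydroxy-5-pentylphenyl 2,4-dimethoxy-6-propylbenzoate; 9 carbon dioxide
Product: 12 4-[(2,4-dimethoxy-6-propylbenzoyl)oxy]-2-hydroxy-6-pentylbenzoic acid, via aryloxymagnesium methyl carbonate 10 (not isolated), via magnesium salicylate chelate 11 (not isolated)
Conditions: MeOMgOCO2Me (from Mg(OMe)2 and CO2, 2 M in DMF, 10 equiv), 120 °C, N2 sweep, 2 h; then cold 1 M HCl, 0 °C
Reagents that add atoms: methoxymagnesium methyl carbonate (the carrier of carbon dioxide 9), CO[Mg]OC(=O)OC
Why: The phenol of 8 exchanges onto magnesium to give the aryloxymagnesium methyl carbonate 10, in which the carbonate ligand hands carbon dioxide to an ortho carbon of ring B through a six-membered, magnesium-templated transition state; loss of the ring proton restores aromaticity and gives the magnesium salicylate chelate 11. The closest known reaction type is the Kolbe–Schmitt-type ortho-carboxylation of phenols with MeOMgOCO2Me, which converts 5-alkylresorcinols and their mono-O-substituted derivatives into 2-hydroxy-6-alkylbenzoic acids. The carboxylation is reversible at 120 °C and should be pulled forward by the stability of chelate 11 and by sweeping out methanol. No ring of the target is closed and no stereocentre is formed; the six-membered magnesium chelate ring of 11 is opened again by acid. Site selectivity is needed between C1 and C3, the two carbons ortho to the free hydroxyl: C1 is para to the acyloxy oxygen and corresponds to the position carboxylated in the parent resorcinol, whereas a carboxylate at C3 would sit between the phenoxide and the twisted, di-ortho-substituted aroyloxy group, so under reversible conditions the C1 chelate should prevail. Chemoselectivity is needed against methanolysis of the depside, and the methoxy and propyl groups that flank the ring A carbonyl shield it from attack. Work-up with cold dilute HCl should free 12 without the heating in acid that would decarboxylate it.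

## Compound list

1 | 5-propylbenzene-1,3-diol (divarinol) | CCCc1cc(O)cc(O)c1 | starting material
2 | 1,3-dimethoxy-5-propylbenzene | CCCc1cc(OC)cc(OC)c1 | intermediate
3 | N-[(2,4-dimethoxy-6-propylphenyl)methylidene]-N-methylmethanaminium chloride | CCCc1cc(OC)cc(OC)c1C=[N+](C)C.[Cl-] | intermediate (not isolated)
4 | 2,4-dimethoxy-6-propylbenzaldehyde | CCCc1cc(OC)cc(OC)c1C=O | intermediate
5 | 2,4-dimethoxy-6-propylbenzoic acid | CCCc1cc(OC)cc(OC)c1C(=O)O | intermediate
6 | olivetol (5-pentylbenzene-1,3-diol) | CCCCCc1cc(O)cc(O)c1 | starting material
7 | 2,4-dimethoxy-6-propylbenzoyl chloride | CCCc1cc(OC)cc(OC)c1C(Cl)=O | intermediate (not isolated)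
8 | 3-hydroxy-5-pentylphenyl 2,4-dimethoxy-6-propylbenzoate | CCCCCc1cc(O)cc(OC(=O)c2c(CCC)cc(OC)cc2OC)c1 | intermediate
9 | carbon dioxide | O=C=O | starting material
10 | {3-[(2,4-dimethoxy-6-propylbenzoyl)oxy]-5-pentylphenoxy}magnesium methyl carbonate | CCCCCc1cc(O[Mg]OC(=O)OC)cc(OC(=O)c2c(CCC)cc(OC)cc2OC)c1 | intermediate (not isolated)
11 | magnesium 4-[(2,4-dimethoxy-6-propylbenzoyl)oxy]-2-oxido-6-pentylbenzoate (cyclic chelate) | CCCCCc1cc(OC(=O)c3c(CCC)cc(OC)cc3OC)cc2O[Mg]OC(=O)c12 | intermediate (not isolated)
12 | 4-[(2,4-dimethoxy-6-propylbenzoyl)oxy]-2-hydroxy-6-pentylbenzoic acid | CCCCCc1cc(OC(=O)c2c(CCC)cc(OC)cc2OC)cc(O)c1C(=O)O | target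

## Step count and risk

Total step count: 5. Longest linear sequence: 5 steps (1 to 12); olivetol 6 and carbon dioxide 9 enter as purchased materials.

**Step 5 (key step).** Three things may go wrong.
- The carboxylation may stall or run backwards. The acyloxy group is a much weaker donor than the second phenoxide of a resorcinol, so the equilibrium towards chelate 11 is less favourable. The acid can also lose carbon dioxide if the work-up is allowed to warm.
- The depside may be cleaved by methoxide, or by dimethylamine formed from DMF at 120 °C, or by acyl transfer between magnesium phenoxides.
- Carbon dioxide may be delivered to C3 instead of C1. C3 is para to the pentyl group, and an alkyl group donates about as well as an acyloxy group, so the preference for C1 rests mainly on the crowding of the C3 chelate and is not assured.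

Fallback: the carboxyl is installed before the ester, on the free resorcinol, where this carboxylation is on firm ground. The fallback sets out from 6 and 7. Olivetol 6 is carboxylated with MeOMgOCO2Me in DMF at 120 °C to give 2,4-dihydroxy-6-pentylbenzoic acid F1. The carboxylate is benzylated (BnBr, KHCO3, DMF) to benzyl 2,4-dihydroxy-6-pentylbenzoate F2. The C4 hydroxyl of F2 is acylated with 7 (Et3N, DMAP, CH2Cl2); the C2 hydroxyl is tied up in a hydrogen bond to the ester carbonyl and should stay free. This gives benzyl 4-[(2,4-dimethoxy-6-propylbenzoyl)oxy]-2-hydroxy-6-pentylbenzoate F3, and hydrogenolysis (H2, Pd/C, EtOAc, rt) returns to the route at 12.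

**Step 4.** Over-acylation to the bis-ester and slow acylation by the di-ortho-substituted chloride 7 may occur, with hydrolysis of 7 taking over if the coupling drags.

Fallback: the statistical step is moved onto cheap material. Olivetol 6 is monobenzylated (BnBr 1 equiv, K2CO3, DMF) to 3-(benzyloxy)-5-pentylphenol F4, which is separated from the bis-ether and from recovered 6. Its single phenol is acylated with 7 (NaH, THF, 0 °C to rt) to 3-(benzyloxy)-5-pentylphenyl 2,4-dimethoxy-6-propylbenzoate F5. Hydrogenolysis (H2, Pd/C, EtOAc) returns to the route at 8.

**Step 2.** Formylation may also occur between the two methoxy groups, or conversion may stall, which lowers the supply of 4.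

Fallback: the carbon is introduced through a halogen–metal exchange instead. Arene 2 is brominated with NBS in MeCN at 0 °C, which should go para to a methoxy group and avoid the carbon between the two ethers, to give 2-bromo-1,5-dimethoxy-3-propylbenzene F6. Lithium–bromine exchange (n-BuLi, THF, −78 °C) and quenching with CO2 then lead straight to acid 5, bypassing 4 and step 3.

## Further compounds

F1 | step 5 | 2,4-dihydroxy-6-pentylbenzoic acid (olivetolic acid) | CCCCCc1cc(O)cc(O)c1C(=O)O
F2 | step 5 | benzyl 2,4-dihydroxy-6-pentylbenzoate | CCCCCc1cc(O)cc(O)c1C(=O)OCc1ccccc1
F3 | step 5 | benzyl 4-[(2,4-dimethoxy-6-propylbenzoyl)oxy]-2-hydroxy-6-pentylbenzoate | CCCCCc1cc(OC(=O)c2c(CCC)cc(OC)cc2OC)cc(O)c1C(=O)OCc1ccccc1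
F4 | step 4 | 3-(benzyloxy)-5-pentylphenol | CCCCCc1cc(O)cc(OCc2ccccc2)c1
F5 | step 4 | 3-(benzyloxy)-5-pentylphenyl 2,4-dimethoxy-6-propylbenzoate | CCCCCc1cc(OCc2ccccc2)cc(OC(=O)c2c(CCC)cc(OC)cc2OC)c1
F6 | step 2 | 2-bromo-1,5-dimethoxy-3-propylbenzene | CCCc1cc(OC)cc(OC)c1Br
A1 | alternative 1 | benzyl 2-(benzyloxy)-4-[(2,4-dimethoxy-6-propylbenzoyl)oxy]-6-pentylbenzoate | CCCCCc1cc(OC(=O)c2c(CCC)cc(OC)cc2OC)cc(OCc2ccccc2)c1C(=O)OCc1ccccc1
A2 | alternative 1 | benzyl 2-(benzyloxy)-4-(hex-2-ynoyloxy)-6-pentylbenzoate | CCCCCc1cc(OC(=O)C#CCCC)cc(OCc2ccccc2)c1C(=O)OCc1ccccc1
A3 | alternative 1 | 1,3-dimethoxy-1-(trimethylsilyloxy)buta-1,3-diene | COC(=C)C=C(OC)O[Si](C)(C)C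
A4 | alternative 1 | benzyl 2-(benzyloxy)-4-hydroxy-6-pentylbenzoate | CCCCCc1cc(O)cc(OCc2ccccc2)c1C(=O)OCc1ccccc1
A5 | alternative 2 | benzyl 2-(benzyloxy)-4-[(2,4-dihydroxy-6-propylbenzoyl)oxy]-6-pentylbenzoate | CCCCCc1cc(OC(=O)c2c(CCC)cc(O)cc2O)cc(OCc2ccccc2)c1C(=O)OCc1ccccc1
A6 | alternative 2 | 6-(2,4-dioxoheptyl)-2,2-dimethyl-4H-1,3-dioxin-4-one | CCCC(=O)CC(=O)CC1=CC(=O)OC(C)(C)O1
A7 | alternative 2 | benzyl 2-(benzyloxy)-6-pentyl-4-[(3,5,7-trioxodecanoyl)oxy]benzoate | CCCCCc1cc(OC(=O)CC(=O)CC(=O)CC(=O)CCC)cc(OCc2ccccc2)c1C(=O)OCc1ccccc1
A8 | alternative 3 | tert-butyl 4-[(2,4-dimethoxy-6-propylbenzoyl)oxy]-2-(methoxymethoxy)-6-pentylbenzoate | CCCCCc1cc(OC(=O)c2c(CCC)cc(OC)cc2OC)cc(OCOC)c1C(=O)OC(C)(C)C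
A9 | alternative 3 | [4-(tert-butoxycarbonyl)-3-(methoxymethoxy)-5-pentylphenyl]boronic acid | CCCCCc1cc(B(O)O)cc(OCOC)c1C(=O)OC(C)(C)C
A10 | alternative 3 | 2,4-dimethoxy-6-propylbenzoic acid | CCCc1cc(OC)cc(OC)c1C(=O)O
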